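**Retrosynthetic overview**

1. Numbering: ring A is O1, C2 (guaiacyl), C3 (CH2OH, carbon C9), C4 (side chain with carbinol carbon C7'), C5. The strategy rests on the chain O(carbinol)–C7'–C4–C3–C9, which can be closed as a γ-lactone on which C7', C4 and C3 are all trans, as the target requires.
2. Ring A is opened last at O1–C2 (DDQ oxidation of the guaiacyl CH2, capture by the C5 hydroxyl). The C7'/C9 diol is then folded back into the lactone, and the C3–CH2Ar bond is cut as an enolate alkylation.
3. C5 derives from a carboxylate on C4. The resulting trans 2-aryl-5-oxooxolane-3-carboxylate comes in one operation from a racemizing 2-aroylsuccinate by asymmetric transfer hydrogenation with dynamic kinetic resolution and lactonization.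
4. The aroylsuccinate comes from 3,4-bis(benzyloxy)benzoic acid, allyl acetate and methyl bromoacetate (Claisen acylation, then alkylation).
5. Ring order: temporary lactone (step 4, opened in step 10), then ring A (step 13).

Key step: step 4

Remark on the chemistry: the (R,R)-TsDPEN ligand is assumed to give the (R)-aryl carbinol, as it does with aryl methyl ketones; if the α-branched ketone responds in the opposite sense, the (S,S) ligand is used.

**Route**

Step 1
Reactants: 1 3,4-bis(benzyloxy)benzoic acid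
Product: 2 3,4-bis(benzyloxy)benzoyl chloride
Conditions: (COCl)2, DMF (cat.), CH2Cl2, 0 °C to rt
Reagents that add atoms: oxalyl chloride, ClC(=O)C(=O)Cl
Why: Acid chloride formation through the Vilsmeier-type chloroiminium species is routine and leaves aryl benzyl ethers untouched.

Step 2
Reactants: 2 3,4-bis(benzyloxy)benzoyl chloride; 3 allyl acetate
Product: 4 allyl 3-[3,4-bis(benzyloxy)phenyl]-3-oxopropanoate
Conditions: LiN(iPr)2 (2.2 equiv), 3 (2.2 equiv), THF, −78 °C; then 2, −78 °C; aq. NH4Cl
Reagents that add atoms: none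
Why: Crossed Claisen acylation of the lithium ester enolate by the aroyl chloride, with the second equivalent of enolate deprotonating the β-keto ester as it forms so that it is not acylated twice.

Step 3
Reactants: 4 allyl 3-[3,4-bis(benzyloxy)phenyl]-3-oxopropanoate; 5 methyl bromoacetate
Product: 6 1-allyl 4-methyl 2-[3,4-bis(benzyloxy)benzoyl]butanedioate (racemic, configurationally labile)
Conditions: K2CO3, acetone, rt to 40 °C, 5 (1.05 equiv)
Reagents that add atoms: none
Why: Acetoacetic-ester-type SN2 C-alkylation of the stabilized enolate by the reactive α-bromo ester, with one equivalent of electrophile and the hindered, less acidic product limiting dialkylation.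

Step 4
Reactants: 6 1-allyl 4-methyl 2-[3,4-bis(benzyloxy)benzoyl]butanedioate
Product: 9 allyl (2R,3R)-2-[3,4-bis(benzyloxy)phenyl]-5-oxooxolane-3-carboxylate, via hydroxy diester 7 (not isolated), via lactone epimer mixture 8 (not isolated)
Conditions: RuCl(p-cymene)[(R,R)-TsDPEN] (1 mol %), HCO2H/Et3N (5:2), DMF, 40 °C; then PPTS (cat.), PhMe, 50 °C; then DBU (0.1 equiv), PhMe, 60 °C
Reagents that add atoms: none
Why: Formate converts the ruthenium amide into the Ru–H/N–H species (divalent ruthenium throughout), which passes hydride and proton to the aryl ketone through a six-membered outer-sphere transition state while the α-carbon of the keto ester racemizes through its enol in the amine buffer faster than either enantiomer is reduced. The closest known reaction type is asymmetric transfer hydrogenation with dynamic kinetic resolution of α-substituted β-keto esters and amides, followed by lactonization of the hydroxy ester. The benzylic hydroxyl then closes the lactone by 5-exo-trig acyl substitution on the methyl ester with loss of methanol, the allyl ester being able to give only a four-membered ring. The carbinol carbon (R) is set by the (R,R)-TsDPEN ligand, with the aryl group next to the p-cymene ring in the favoured transition state; the ester-bearing carbon is set first by the dynamic resolution (syn hydroxy ester expected) and finally by thermodynamics, since it stays enolizable next to the allyl ester and DBU equilibrates the lactone to the trans isomer. The step needs ketone-selective reduction beside two esters and a terminal alkene, which the outer-sphere hydride transfer to polarized C=O secures, and a facial selectivity independent of the α-configuration, which the aryl/alkyl contrast of the ketone secures. DBU is kept catalytic so that the stereoelectronically disfavoured β-elimination of the lactone carboxylate, which would consume base, cannot exceed the catalyst loading.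

Step 5
Reactants: 9 allyl (2R,3R)-2-[3,4-bis(benzyloxy)phenyl]-5-oxooxolane-3-carboxylate
Product: 10 (2R,3R)-2-[3,4-bis(benzyloxy)phenyl]-5-oxooxolane-3-carboxylic acid
Conditions: Pd(PPh3)4 (3 mol %), morpholine (2 equiv), THF, rt; cold aq. KHSO4
Reagents that add atoms: none
Why: Tsuji–Trost deallylation, in which zerovalent palladium ionizes the allyl ester to a π-allyl complex that morpholine traps, frees the acid under neutral conditions that cannot ionize the electron-rich benzylic lactone C–O bond as a tert-butyl ester cleavage with acid would.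

Step 6
Reactants: 10 (2R,3R)-2-[3,4-bis(benzyloxy)phenyl]-5-oxooxolane-3-carboxylic acid
Product: 11 (4S,5R)-5-[3,4-bis(benzyloxy)phenyl]-4-(hydroxymethyl)oxolan-2-one
Conditions: BH3·SMe2, THF, 0 °C to rt; MeOH quench
Reagents that add atoms: none
Why: Borane reduces the carboxylic acid through its acyloxyborane much faster than the lactone (chemoselective acid reduction, as used on paraconic acids) and touches no stereocentre.

Step 7
Reactants: 11 (4S,5R)-5-[3,4-bis(benzyloxy)phenyl]-4-(hydroxymethyl)oxolan-2-one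
Product: 12 (4S,5R)-5-[3,4-bis(benzyloxy)phenyl]-4-{[(tert-butyldiphenylsilyl)oxy]methyl}oxolan-2-one
Conditions: TBDPSCl, imidazole, DMF, 0 °C to rt
Reagents that add atoms: tert-butyl(chloro)diphenylsilane, CC(C)(C)[Si](Cl)(c1ccccc1)c1ccccc1
Why: Imidazole-promoted silylation of the primary alcohol is fast enough to outrun translactonization of the hydroxymethyl lactone, and the TBDPS ether resists LiAlH4 and O-to-O migration later.

Step 8
Reactants: 13 4-(benzyloxy)-3-methoxybenzyl alcohol
Product: 14 4-(benzyloxy)-3-methoxybenzyl bromide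
Conditions: PBr3 (0.4 equiv), Et2O, 0 °C; used crude at once
Reagents that add atoms: phosphorus tribromide, BrP(Br)Br
Why: Conversion of the benzylic alcohol through its phosphite ester to the bromide by bromide displacement is standard, and the labile electron-rich bromide is not stored.

Step 9
Reactants: 12 (4S,5R)-5-[3,4-bis(benzyloxy)phenyl]-4-{[(tert-butyldiphenylsilyl)oxy]methyl}oxolan-2-one; 14 4-(benzyloxy)-3-methoxybenzyl bromide
Product: 15 (3R,4S,5R)-3-[4-(benzyloxy)-3-methoxybenzyl]-5-[3,4-bis(benzyloxy)phenyl]-4-{[(tert-butyldiphenylsilyl)oxy]methyl}oxolan-2-one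
Conditions: LiN(SiMe3)2 (1.1 equiv), THF, −78 °C; then 14, −78 to −30 °C
Reagents that add atoms: none
Why: Lactone enolate alkylation in which the benzyl bromide approaches the enolate face anti to the neighbouring CH2OTBDPS group, setting C3 trans to C4 and giving the all-trans lactone; the enolate has no β-leaving group.

Step 10
Reactants: 15 (3R,4S,5R)-3-[4-(benzyloxy)-3-methoxybenzyl]-5-[3,4-bis(benzyloxy)phenyl]-4-{[(tert-butyldiphenylsilyl)oxy]methyl}oxolan-2-one
Product: 16 (1R,2S,3R)-3-[4-(benzyloxy)-3-methoxybenzyl]-1-[3,4-bis(benzyloxy)phenyl]-2-{[(tert-butyldiphenylsilyl)oxy]methyl}butane-1,4-diol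
Conditions: LiAlH4, THF, 0 °C; Fieser work-up
Reagents that add atoms: none
Why: Hydride reduction of the lactone opens the template to the C9 primary alcohol and the C7' carbinol without touching a stereocentre, the silyl and benzyl ethers being stable at 0 °C.

Step 11
Reactants: 16 (1R,2S,3R)-3-[4-(benzyloxy)-3-methoxybenzyl]-1-[3,4-bis(benzyloxy)phenyl]-2-{[(tert-butyldiphenylsilyl)oxy]methyl}butane-1,4-diol
Product: 17 (1R,2S,3R)-3-[4-(benzyloxy)-3-methoxybenzyl]-1-[3,4-bis(benzyloxy)phenyl]-2-{[(tert-butyldiphenylsilyl)oxy]methyl}butane-1,4-diyl diacetate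
Conditions: Ac2O, pyridine, DMAP (cat.), CH2Cl2, rt
Reagents that add atoms: acetic anhydride, CC(=O)OC(C)=O
Why: DMAP-catalysed acylation caps both hydroxyls, and the acetate on C7' both keeps that oxygen out of the later ring closure and deactivates its benzylic C–H towards DDQ.

Step 12
Reactants: 17 (1R,2S,3R)-3-[4-(benzyloxy)-3-methoxybenzyl]-1-[3,4-bis(benzyloxy)phenyl]-2-{[(tert-butyldiphenylsilyl)oxy]methyl}butane-1,4-diyl diacetate
Product: 18 (1R,2S,3R)-3-[4-(benzyloxy)-3-methoxybenzyl]-1-[3,4-bis(benzyloxy)phenyl]-2-(hydroxymethyl)butane-1,4-diyl diacetate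
Conditions: HF·pyridine, pyridine, THF, 0 °C to rt
Reagents that add atoms: none
Why: Fluoride cleavage of the Si–O bond under buffered, slightly acidic conditions frees only the C5 hydroxyl and avoids the base-induced 1,3-acetyl shift from the C7' oxygen.

Step 13
Reactants: 18 (1R,2S,3R)-3-[4-(benzyloxy)-3-methoxybenzyl]-1-[3,4-bis(benzyloxy)phenyl]-2-(hydroxymethyl)butane-1,4-diyl diacetate
Product: 19 [(2S,3R,4S)-4-{(R)-acetoxy[3,4-bis(benzyloxy)phenyl]methyl}-2-[4-(benzyloxy)-3-methoxyphenyl]oxolan-3-yl]methyl acetate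
Conditions: DDQ (1.1 equiv), 4 Å molecular sieves, CH2Cl2, 0 °C to rt
Reagents that add atoms: none
Why: DDQ oxidative benzylic C–H etherification, in which hydride abstraction from the CH2 para to the benzyloxy group gives a p-alkoxybenzyl cation that the C5 hydroxyl captures by 5-exo closure of ring A, the aryl group taking the less hindered position trans to the C3 CH2OAc group and so setting C2 as S.

Step 14
Reactants: 19 [(2S,3R,4S)-4-{(R)-acetoxy[3,4-bis(benzyloxy)phenyl]methyl}-2-[4-(benzyloxy)-3-methoxyphenyl]oxolan-3-yl]methyl acetate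
Product: 20 (R)-[(3S,4R,5S)-5-[4-(benzyloxy)-3-methoxyphenyl]-4-(hydroxymethyl)oxolan-3-yl][3,4-bis(benzyloxy)phenyl]methanol
Conditions: K2CO3 (cat.), MeOH/THF, rt
Reagents that add atoms: none
Why: Base-catalysed transesterification with methanol removes both acetates and leaves the ethers and all stereocentres untouched.

Step 15
Reactants: 20 (R)-[(3S,4R,5S)-5-[4-(benzyloxy)-3-methoxyphenyl]-4-(hydroxymethyl)oxolan-3-yl][3,4-bis(benzyloxy)phenyl]methanol
Product: 21 (2S,3R,4S)-4-[(R)-(3,4-dihydroxyphenyl)(hydroxy)methyl]-2-(4-hydroxy-3-methoxyphenyl)-3-(hydroxymethyl)oxolane (CNP0197133.1)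
Conditions: H2 (1 atm), Pd/C (10% palladium on carbon), EtOAc/MeOH, rt; stopped after three equivalents of H2; work-up under argon
Reagents that add atoms: none
Why: Hydrogenolysis of the three aryl benzyl ethers is much faster under neutral conditions than cleavage of the two benzylic C–O bonds of the skeleton (C2–O1 and C7'–OH), so the reaction can be stopped at the triphenol.

**Compound list**

1 | 3,4-bis(benzyloxy)benzoic acid | O=C(O)c1ccc(OCc2ccccc2)c(OCc2ccccc2)c1 | starting material
2 | 3,4-bis(benzyloxy)benzoyl chloride | O=C(Cl)c1ccc(OCc2ccccc2)c(OCc2ccccc2)c1 | intermediate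
3 | allyl acetate | CC(=O)OCC=C | starting material
4 | allyl 3-[3,4-bis(benzyloxy)phenyl]-3-oxopropanoate | C=CCOC(=O)CC(=O)c1ccc(OCc2ccccc2)c(OCc2ccccc2)c1 | intermediate
5 | methyl bromoacetate | COC(=O)CBr | starting material
6 | 1-allyl 4-methyl 2-[3,4-bis(benzyloxy)benzoyl]butanedioate (racemic) | COC(=O)CC(C(=O)OCC=C)C(=O)c1ccc(OCc2ccccc2)c(OCc2ccccc2)c1 | intermediate
7 | 1-allyl 4-methyl 2-[(R)-[3,4-bis(benzyloxy)phenyl](hydroxy)methyl]butanedioate (carbinol R; C2 epimers, 2R syn expected to predominate) | COC(=O)CC(C(=O)OCC=C)[C@@H](O)c1ccc(OCc2ccccc2)c(OCc2ccccc2)c1 | intermediate (not isolated)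
8 | allyl (2R)-2-[3,4-bis(benzyloxy)phenyl]-5-oxooxolane-3-carboxylate (C3 epimers before equilibration) | O=C1CC(C(=O)OCC=C)[C@H](c2ccc(OCc3ccccc3)c(OCc3ccccc3)c2)O1 | intermediate (not isolated)
9 | allyl (2R,3R)-2-[3,4-bis(benzyloxy)phenyl]-5-oxooxolane-3-carboxylate (trans) | O=C1C[C@@H](C(=O)OCC=C)[C@H](c2ccc(OCc3ccccc3)c(OCc3ccccc3)c2)O1 | intermediate
10 | (2R,3R)-2-[3,4-bis(benzyloxy)phenyl]-5-oxooxolane-3-carboxylic acid | O=C1C[C@@H](C(=O)O)[C@H](c2ccc(OCc3ccccc3)c(OCc3ccccc3)c2)O1 | intermediate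
11 | (4S,5R)-5-[3,4-bis(benzyloxy)phenyl]-4-(hydroxymethyl)oxolan-2-one | O=C1C[C@@H](CO)[C@H](c2ccc(OCc3ccccc3)c(OCc3ccccc3)c2)O1 | intermediate
12 | (4S,5R)-5-[3,4-bis(benzyloxy)phenyl]-4-{[(tert-butyldiphenylsilyl)oxy]methyl}oxolan-2-one | O=C1C[C@@H](CO[Si](c2ccccc2)(c2ccccc2)C(C)(C)C)[C@H](c2ccc(OCc3ccccc3)c(OCc3ccccc3)c2)O1 | intermediate
13 | 4-(benzyloxy)-3-methoxybenzyl alcohol | COc1cc(CO)ccc1OCc1ccccc1 | starting material
14 | 4-(benzyloxy)-3-methoxybenzyl bromide | COc1cc(CBr)ccc1OCc1ccccc1 | intermediate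
15 | (3R,4S,5R)-3-[4-(benzyloxy)-3-methoxybenzyl]-5-[3,4-bis(benzyloxy)phenyl]-4-{[(tert-butyldiphenylsilyl)oxy]methyl}oxolan-2-one (all-trans) | O=C1[C@H](Cc2ccc(OCc3ccccc3)c(OC)c2)[C@@H](CO[Si](c2ccccc2)(c2ccccc2)C(C)(C)C)[C@H](c2ccc(OCc3ccccc3)c(OCc3ccccc3)c2)O1 | intermediate
16 | (1R,2S,3R)-3-[4-(benzyloxy)-3-methoxybenzyl]-1-[3,4-bis(benzyloxy)phenyl]-2-{[(tert-butyldiphenylsilyl)oxy]methyl}butane-1,4-diol | OC[C@H](Cc1ccc(OCc2ccccc2)c(OC)c1)[C@@H](CO[Si](c1ccccc1)(c1ccccc1)C(C)(C)C)[C@@H](O)c1ccc(OCc2ccccc2)c(OCc2ccccc2)c1 | intermediate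
17 | (1R,2S,3R)-3-[4-(benzyloxy)-3-methoxybenzyl]-1-[3,4-bis(benzyloxy)phenyl]-2-{[(tert-butyldiphenylsilyl)oxy]methyl}butane-1,4-diyl diacetate | CC(=O)OC[C@H](Cc1ccc(OCc2ccccc2)c(OC)c1)[C@@H](CO[Si](c1ccccc1)(c1ccccc1)C(C)(C)C)[C@@H](OC(C)=O)c1ccc(OCc2ccccc2)c(OCc2ccccc2)c1 | intermediate
18 | (1R,2S,3R)-3-[4-(benzyloxy)-3-methoxybenzyl]-1-[3,4-bis(benzyloxy)phenyl]-2-(hydroxymethyl)butane-1,4-diyl diacetate | CC(=O)OC[C@H](Cc1ccc(OCc2ccccc2)c(OC)c1)[C@@H](CO)[C@@H](OC(C)=O)c1ccc(OCc2ccccc2)c(OCc2ccccc2)c1 | intermediate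
19 | [(2S,3R,4S)-4-{(R)-acetoxy[3,4-bis(benzyloxy)phenyl]methyl}-2-[4-(benzyloxy)-3-methoxyphenyl]oxolan-3-yl]methyl acetate | COc1cc([C@H]2OC[C@@H]([C@@H](OC(C)=O)c3ccc(OCc4ccccc4)c(OCc4ccccc4)c3)[C@@H]2COC(C)=O)ccc1OCc1ccccc1 | intermediate
20 | (R)-[(3S,4R,5S)-5-[4-(benzyloxy)-3-methoxyphenyl]-4-(hydroxymethyl)oxolan-3-yl][3,4-bis(benzyloxy)phenyl]methanol | COc1cc([C@H]2OC[C@@H]([C@@H](O)c3ccc(OCc4ccccc4)c(OCc4ccccc4)c3)[C@@H]2CO)ccc1OCc1ccccc1 | intermediate
21 | (2S,3R,4S)-4-[(R)-(3,4-dihydroxyphenyl)(hydroxy)methyl]-2-(4-hydroxy-3-methoxyphenyl)-3-(hydroxymethyl)oxolane | COc1cc([C@H]2OC[C@@H]([C@@H](O)c3ccc(O)c(O)c3)[C@@H]2CO)ccc1O | target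

**Step count and risks**

Total steps: 15. Longest linear sequence: 14 (steps 1 to 7 and 9 to 15, from acid 1); step 8 is a one-step side branch.

Steps most likely to fail:

1. Step 4. The α-carbon may racemize more slowly than the hindered, electron-rich aryl ketone is reduced, so the dynamic resolution stays incomplete and selectivity erodes; the base equilibration may also open some lactone by β-elimination. The fallback separates reduction from C–C bond formation; it sets out from keto ester 4 and returns at lactone 9. Transfer hydrogenation of 4 with the same catalyst, where no dynamic resolution is needed, should give allyl (3R)-3-[3,4-bis(benzyloxy)phenyl]-3-hydroxypropanoate F1. Fráter–Seebach alkylation of its dianion (LiN(iPr)2, 2.2 equiv, THF, −78 to −20 °C) with methyl bromoacetate 5 should give the anti hydroxy diester 1-allyl 4-methyl (2S)-2-[(R)-[3,4-bis(benzyloxy)phenyl](hydroxy)methyl]butanedioate F2. This lactonizes (PPTS, PhMe) to the cis lactone allyl (2R,3S)-2-[3,4-bis(benzyloxy)phenyl]-5-oxooxolane-3-carboxylate F3, and catalytic DBU in PhMe then epimerizes the ester-bearing carbon to give 9.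

2. Step 13. DDQ may abstract hydride at the wrong benzylic site or oxidize the product further at its C2–H (a benzylic ether, more easily oxidized than the starting CH2), and the C2 cation may be captured by the catechol ring in a Friedel–Crafts closure to an aryltetralin. The fallback brings C2 in at the alcohol oxidation level and closes ring A by acid-catalysed SN1 etherification; it sets out from lactone 12 and returns at 19.
   - Aldol addition of the lithium enolate of 12 (LiN(SiMe3)2, THF, −78 °C) to 4-(benzyloxy)-3-methoxybenzaldehyde should give the 3,4-trans aldol adduct 3-{[4-(benzyloxy)-3-methoxyphenyl](hydroxy)methyl}-5-[3,4-bis(benzyloxy)phenyl]-4-{[(tert-butyldiphenylsilyl)oxy]methyl}oxolan-2-one F4, as carbinol epimers that converge later.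
   - TESOTf and 2,6-lutidine give its triethylsilyl ether F5.
   - LiAlH4 gives the silyl-protected diol F6.
   - Ac2O, pyridine and DMAP give the diacetate F7.
   - HF·pyridine removes both silyl groups to give the diol diacetate F8, which carries a free C2 carbinol and a free C5 hydroxyl.
   - Catalytic camphorsulfonic acid in CH2Cl2 at 0 °C ionizes only the free benzylic alcohol, and the C5 hydroxyl closes ring A trans to give 19.

3. Step 9. The labile electron-rich benzyl bromide may decompose, proton exchange may lead to double alkylation, and facial selectivity may be incomplete. The fallback replaces alkylation by aldol condensation and conjugate reduction; it sets out from lactone 12 and returns at 15. The aldol adduct F4 (made as above) is dehydrated (MsCl, Et3N, then DBU) to the benzylidene lactone (3E,4S,5R)-3-[4-(benzyloxy)-3-methoxybenzylidene]-5-[3,4-bis(benzyloxy)phenyl]-4-{[(tert-butyldiphenylsilyl)oxy]methyl}oxolan-2-one F9. Conjugate reduction (NaBH4, NiCl2·6H2O, MeOH/THF, 0 °C) followed by DBU equilibration of the α-carbon to the trans arrangement should give 15.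

**Further compounds**

F1 | step 4 | allyl (3R)-3-[3,4-bis(benzyloxy)phenyl]-3-hydroxypropanoate | C=CCOC(=O)C[C@@H](O)c1ccc(OCc2ccccc2)c(OCc2ccccc2)c1
F2 | step 4 | 1-allyl 4-methyl (2S)-2-[(R)-[3,4-bis(benzyloxy)phenyl](hydroxy)methyl]butanedioate (anti) | COC(=O)C[C@H](C(=O)OCC=C)[C@@H](O)c1ccc(OCc2ccccc2)c(OCc2ccccc2)c1
F3 | step 4 | allyl (2R,3S)-2-[3,4-bis(benzyloxy)phenyl]-5-oxooxolane-3-carboxylate (cis) | O=C1C[C@H](C(=O)OCC=C)[C@H](c2ccc(OCc3ccccc3)c(OCc3ccccc3)c2)O1
F4 | step 13 | (3S,4S,5R)-3-{[4-(benzyloxy)-3-methoxyphenyl](hydroxy)methyl}-5-[3,4-bis(benzyloxy)phenyl]-4-{[(tert-butyldiphenylsilyl)oxy]methyl}oxolan-2-one (carbinol epimers) | O=C1[C@H](C(O)c2ccc(OCc3ccccc3)c(OC)c2)[C@@H](CO[Si](c2ccccc2)(c2ccccc2)C(C)(C)C)[C@H](c2ccc(OCc3ccccc3)c(OCc3ccccc3)c2)O1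
F5 | step 13 | triethylsilyl ether of F4 | O=C1[C@H](C(O[Si](CC)(CC)CC)c2ccc(OCc3ccccc3)c(OC)c2)[C@@H](CO[Si](c2ccccc2)(c2ccccc2)C(C)(C)C)[C@H](c2ccc(OCc3ccccc3)c(OCc3ccccc3)c2)O1
F6 | step 13 | 1-[3,4-bis(benzyloxy)phenyl]-2-{[(tert-butyldiphenylsilyl)oxy]methyl}-3-{[4-(benzyloxy)-3-methoxyphenyl][(triethylsilyl)oxy]methyl}butane-1,4-diol (backbone configured as in 16) | OC[C@H](C(O[Si](CC)(CC)CC)c1ccc(OCc2ccccc2)c(OC)c1)[C@@H](CO[Si](c1ccccc1)(c1ccccc1)C(C)(C)C)[C@@H](O)c1ccc(OCc2ccccc2)c(OCc2ccccc2)c1
F7 | step 13 | diacetate of F6 | CC(=O)OC[C@H](C(O[Si](CC)(CC)CC)c1ccc(OCc2ccccc2)c(OC)c1)[C@@H](CO[Si](c1ccccc1)(c1ccccc1)C(C)(C)C)[C@@H](OC(C)=O)c1ccc(OCc2ccccc2)c(OCc2ccccc2)c1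
F8 | step 13 | 1-[3,4-bis(benzyloxy)phenyl]-3-{[4-(benzyloxy)-3-methoxyphenyl](hydroxy)methyl}-2-(hydroxymethyl)butane-1,4-diyl diacetate | CC(=O)OC[C@H](C(O)c1ccc(OCc2ccccc2)c(OC)c1)[C@@H](CO)[C@@H](OC(C)=O)c1ccc(OCc2ccccc2)c(OCc2ccccc2)c1
F9 | step 9 | (3E,4S,5R)-3-[4-(benzyloxy)-3-methoxybenzylidene]-5-[3,4-bis(benzyloxy)phenyl]-4-{[(tert-butyldiphenylsilyl)oxy]methyl}oxolan-2-one | O=C1/C(=C/c2ccc(OCc3ccccc3)c(OC)c2)[C@@H](CO[Si](c2ccccc2)(c2ccccc2)C(C)(C)C)[C@H](c2ccc(OCc3ccccc3)c(OCc3ccccc3)c2)O1
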